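The numbers in the tables come from a simulation with made-up constants; scatter was added.

The easy mistake with a catalyst is to take the slope of an early run, multiply it by the hours, and believe the target climbs in a straight line until the charge is used.

| flask | starting material | protic impurity | free catalyst | remark | time |
|---|---|---|---|---|---|
| ochre | 22 mM | 10 mM | 0.98 mM | run made earlier |  |
| Tuesday's | 6.0 mM | 40.0 mM | 3.0 mM |  | 2.5 h |
| Friday's | 5.0 mM | 6.00 mM | 0.50 mM |  | 2.5 h |
| Saturday's | 20 mM | 10.0 mM | 0.98 mM |  | 2.5 h |
| Sunday's | 6.0 mM | 10.0 mM | 0.30 mM |  | 2.5 h |
| Monday's | 20 mM | 10.0 mM | 2.0 mM |  | 2.5 h |
| Wednesday's | 30 mM | 30.0 mM | 0.98 mM |  | 2.5 h |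

ochre run (percent of the starting material charged): time / min: target / % = 2.50: 0.7; 8.00: 5.1; 15.0: 8.1; 20.0: 9.7; 30.0: 16.0

(each reading ± 0.5 percentage points)

- in percentages every species weighs as the starting material in it: one idle adduct counts as two
- for target the idle adduct is counted in
- steps thought possible: starting material + target <-> idle adduct; catalyst intermediate B -> free catalyst + target; catalyst intermediate A <-> catalyst intermediate B; starting material + protic impurity -> quenched substrate; starting material + free catalyst <-> catalyst intermediate A
- in an amount of target, one idle adduct counts as one target
- no earlier run changes the charge of protic impurity; that part of a forecast is a guess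
- no earlier run changes the charge of free catalyst; that part of a forecast is a guess

- all flasks from highest to lowest amount of target, in percent of the starting material charged, at 2.5 h (Tuesday's / Friday's / Saturday's / Sunday's / Monday's / Wednesday's)
- the amount of target, in percent of the starting material charged of the flask you put first, at 2.5 h
- the amount of target, in percent of the starting material charged of the flask you put last, at 2.5 h

The ochre run covers too little of its curve to show whether its slope holds, but I expect the rate to fall as the starting material goes, so I work with the fraction left. I assume the catalyst takes a fixed fraction of the remaining starting material each minute, in proportion to the catalyst charged, which is a pseudo-first-order picture. From the last ochre reading, 16.0% at 30.0 min, with its scatter of 0.5 percentage points, I read the clearing constant, the fraction of what remains that turns to target per minute: 0.00581 min⁻¹ at 0.98 mM of catalyst.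

Now take Sunday's in slow motion, the flask with the smallest catalyst charge, 0.30 mM. In the first instants free catalyst picks up starting material and passes through catalyst intermediates A and B. The ochre run shows this start as 0.7% at 2.50 min, a delay far shorter than the run of 2.5 h, so I ignore it. Through the middle, Sunday's clearing constant is the ochre one scaled down by the catalyst, and the protic impurity takes its own fraction, which no earlier run measures. At the end, leaving the impurity out, 76.6% remains and the target is 23.4%, idle adduct counted in. The straight line would have said 89.8%. I commit to Sunday's last, near that 23.4%.

The forecast, which puts Wednesday's last where I put Sunday's, reads Monday's > Tuesday's > Friday's > Saturday's > Sunday's > Wednesday's, with 75% first and 33% last, and says "Wednesday's also loses heavily to impurity".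

The flasks give Monday's > Tuesday's > Saturday's > Friday's > Wednesday's > Sunday's, with 73.6% first and 30.0% last.

    starting material + target ⇌ idle adduct, settled at all times (K = 91.0 M⁻¹)
    catalyst intermediate B → free catalyst + target (k = 0.586 min⁻¹)
    catalyst intermediate A ⇌ catalyst intermediate B (K = 0.610, k = 6.54 min⁻¹)
    starting material + protic impurity → quenched substrate (k = 0.548 M⁻¹ min⁻¹)
    starting material + free catalyst ⇌ catalyst intermediate A (K = 47.0 M⁻¹, k = 884 M⁻¹ min⁻¹)

At 2.5 h Sunday's holds quenched substrate at 38.8%, more than the 30.0% of target, where I reckoned 23.4% with the impurity left out. With 0.12 mM of catalyst in the same flask, the clearing constant gives 10.1%, a fall by a factor of 2.32 from Sunday's, and the flask falls by a factor of 2.17, to 13.8%.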